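**Plan**

- Retrosynthesis: the C3–Br bond and both benzyl ethers go last. Ring C is then cut at C2–C3 and C3–C4, which removes C3 as a carbene carbon and leaves a 2-aryl-3-siloxybenzofuran. That is cut at C3–C3a (acylation) and at the ether O–C2 bond (alkylation), giving a pentaoxygenated phenol and an α-bromo arylacetate.
- Feature used: C3 is the only CH of ring C and lies between the aryl-bearing C2 and the carbonyl C4, so ring C is a 2-arylbenzofuran-3-one plus one inserted carbon. Ring A keeps a single unsubstituted carbon, so the furanone can close in one way only.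
- Forward: ring A is dressed first (syringol, then two successive bromine-to-oxygen exchanges). Ring B arrives with the ether linkage, the five-membered furanone closes by Friedel–Crafts acylation, and dibromocarbene expands it to the six-membered ring C.
- Stereochemistry: the target has no stereocentre. The one stereocentre met on the way (the aryl-bearing carbon from the α-bromo ester to the coumaranone) is racemic and vanishes on enol silylation.

Key step: step 12

Remark: the dibromination in step 2 is taken to occur at the two positions that are ortho to one methoxy group and para to the other, as is usual for 1,2,3-trialkoxybenzenes.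

**Route**

Step 1
Reactants: 1 syringol (2,6-dimethoxyphenol); 2 benzyl bromide
Product: 3 2-(benzyloxy)-1,3-dimethoxybenzene
Conditions: K2CO3, DMF, 60 °C
Reagents that add atoms: none
Why: Williamson etherification of the only nucleophilic site; the flanked phenol is acidic enough for carbonate and should benzylate cleanly on warming.

Step 2
Reactants: 3 2-(benzyloxy)-1,3-dimethoxybenzene
Product: 4 3-(benzyloxy)-1,5-dibromo-2,4-dimethoxybenzene
Conditions: NBS (2.2 equiv), MeCN, 0 °C to 40 °C
Reagents that add atoms: N-bromosuccinimide, O=C1CCC(=O)N1Br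
Why: Electrophilic aromatic bromination; each of the two positions attacked is ortho to one methoxy group and para to the other, whereas the remaining CH is meta to both and para only to the twisted central benzyloxy group.

Step 3
Reactants: 4 3-(benzyloxy)-1,5-dibromo-2,4-dimethoxybenzene
Product: 7 3-(benzyloxy)-5-bromo-2,4-dimethoxyphenol, via aryllithium 5 (not isolated), via dimethyl arylboronate 6 (not isolated)
Conditions: n-BuLi (1.0 equiv), THF, −78 °C; B(OMe)3, −78 °C to 0 °C; AcOH, 30% aq H2O2, 0 °C to rt
Reagents that add atoms: hydrogen peroxide, OO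
Why: Bromine–lithium exchange with one equivalent of n-BuLi should stop after one bromine, as it does for 1,5-dibromo-2,4-dimethoxybenzene, because the electron-rich monolithio arene resists a second exchange; borylation and peroxide oxidation (1,2-aryl shift from boron to oxygen) then deliver the phenol.

Step 4
Reactants: 7 3-(benzyloxy)-5-bromo-2,4-dimethoxyphenol; 2 benzyl bromide
Product: 8 1,3-bis(benzyloxy)-5-bromo-2,4-dimethoxybenzene
Conditions: K2CO3, DMF, rt
Reagents that add atoms: none
Why: Williamson etherification of the single free phenol.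

Step 5
Reactants: 8 1,3-bis(benzyloxy)-5-bromo-2,4-dimethoxybenzene
Product: 11 3,5-bis(benzyloxy)-2,4-dimethoxyphenol, via aryllithium 9 (not isolated), via dimethyl arylboronate 10 (not isolated)
Conditions: n-BuLi (1.05 equiv), THF, −78 °C; B(OMe)3, −78 °C to 0 °C; AcOH, 30% aq H2O2, 0 °C to rt
Reagents that add atoms: hydrogen peroxide, OO
Why: Bromine–lithium exchange at −78 °C is much faster than deprotonation of the benzylic ether positions; borylation and oxidation convert the remaining bromide into the phenol that will become O1 of the heterocycle.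

Step 6
Reactants: 12 3,4,5-trimethoxyphenylacetic acid
Product: 13 methyl 2-(3,4,5-trimethoxyphenyl)acetate
Conditions: MeOH, H2SO4 (cat.), reflux
Reagents that add atoms: methanol, CO
Why: Fischer esterification of an unhindered arylacetic acid.

Step 7
Reactants: 13 methyl 2-(3,4,5-trimethoxyphenyl)acetate
Product: 16 methyl 2-bromo-2-(3,4,5-trimethoxyphenyl)acetate (racemic), via lithium enolate 14 (not isolated), via silyl ketene acetal 15 (not isolated)
Conditions: LiN(SiMe3)2, THF, −78 °C; Me3SiCl, −78 °C; NBS, −78 °C to 0 °C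
Reagents that add atoms: N-bromosuccinimide, O=C1CCC(=O)N1Br
Why: α-Bromination of an ester through its silyl ketene acetal; the ketene acetal is far more nucleophilic than the trimethoxyphenyl ring, so bromine should go to the α-carbon and not onto ring B, and silyl trapping prevents over-bromination.

Step 8
Reactants: 11 3,5-bis(benzyloxy)-2,4-dimethoxyphenol; 16 methyl 2-bromo-2-(3,4,5-trimethoxyphenyl)acetate
Product: 17 methyl 2-[3,5-bis(benzyloxy)-2,4-dimethoxyphenoxy]-2-(3,4,5-trimethoxyphenyl)acetate (racemic)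
Conditions: K2CO3, DMF, rt to 50 °C
Reagents that add atoms: none
Why: SN2 O-alkylation of a phenoxide by an activated benzylic α-bromo ester that has no β-hydrogen to eliminate.

Step 9
Reactants: 17 methyl 2-[3,5-bis(benzyloxy)-2,4-dimethoxyphenoxy]-2-(3,4,5-trimethoxyphenyl)acetate
Product: 18 2-[3,5-bis(benzyloxy)-2,4-dimethoxyphenoxy]-2-(3,4,5-trimethoxyphenyl)acetic acid (racemic)
Conditions: LiOH, THF–MeOH–H2O, rt; then 1 M HCl
Reagents that add atoms: lithium hydroxide, [Li+].[OH-]
Why: Saponification of a methyl ester; nothing else in the molecule is base-labile and the stereocentre is racemic anyway.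

Step 10
Reactants: 18 2-[3,5-bis(benzyloxy)-2,4-dimethoxyphenoxy]-2-(3,4,5-trimethoxyphenyl)acetic acid
Product: 20 4,6-bis(benzyloxy)-5,7-dimethoxy-2-(3,4,5-trimethoxyphenyl)-1-benzofuran-3(2H)-one (racemic), via mixed trifluoroacetic anhydride 19 (not isolated)
Conditions: (CF3CO)2O (1.5 equiv), CH2Cl2, 0 °C to rt, argon; aq NaHCO3 work-up
Reagents that add atoms: none
Why: Intramolecular Friedel–Crafts acylation through the mixed anhydride; the only free carbon of ring A is ortho, ortho and para to three oxygen donors, so the five-membered ring should close without a Lewis acid and the benzyl ethers should survive.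

Step 11
Reactants: 20 4,6-bis(benzyloxy)-5,7-dimethoxy-2-(3,4,5-trimethoxyphenyl)-1-benzofuran-3(2H)-one
Product: 21 {[4,6-bis(benzyloxy)-5,7-dimethoxy-2-(3,4,5-trimethoxyphenyl)-1-benzofuran-3-yl]oxy}(tert-butyl)dimethylsilane
Conditions: TBSOTf, Et3N, CH2Cl2, 0 °C, argon (crude 20 used at once)
Reagents that add atoms: tert-butyldimethylsilyl trifluoromethanesulfonate, CC(C)(C)[Si](C)(C)OS(=O)(=O)C(F)(F)F
Why: Soft enolisation and O-silylation of a ketone; O-silylation is favoured because it creates the aromatic benzofuran, and immediate trapping guards the autoxidation-prone C2–H of the coumaranone.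

Step 12
Reactants: 21 {[4,6-bis(benzyloxy)-5,7-dimethoxy-2-(3,4,5-trimethoxyphenyl)-1-benzofuran-3-yl]oxy}(tert-butyl)dimethylsilane; 22 bromoform
Product: 25 5,7-bis(benzyloxy)-3-bromo-6,8-dimethoxy-2-(3,4,5-trimethoxyphenyl)-4H-chromen-4-one, via dibromocyclopropane 23 (not isolated), via 3-bromo-4-siloxyflavylium bromide 24 (not isolated)
Conditions: KOtBu (3 equiv), CHBr3 (1.5 equiv, slow addition), toluene–hexane, −30 °C to rt, argon
Reagents that add atoms: none
Why: Proposed new method: dibromocarbene, released from CHBr3 by KOtBu, is an electrophilic singlet carbene and should add in a cheletropic [2+1] manner to the C2=C3 bond of 21, which carries two oxygen donors and is the most electron-rich π bond present, to give cyclopropane 23. In 23 the endo bromine is cis to the furan ring bonds, so the disrotatory cyclopropyl-to-allyl cation opening (Woodward–Hoffmann–DePuy, inward rotation enforced by the ring) can expel it while the old C2–C3 σ bond breaks, leaving the aromatic 3-bromo-4-siloxyflavylium ion 24 in which the carbene carbon has become C3, bonded to both C2 and C4. Bromide or tert-butoxide then takes the silyl group from oxygen and uncovers the C4 carbonyl of 25. The closest known reactions are the dihalocarbene ring expansions of cyclic silyl enol ethers to 2-halo-enones and the Ciamician–Dennstedt one-carbon insertions into indoles, pyrroles and benzofurans; applying the sequence to a 2-aryl-3-siloxybenzofuran to reach a flavone is the untested part. Ring C is not closed by a cyclisation but grows from the five-membered furan by insertion of one carbon (three-membered ring closure, then electrocyclic opening of the shared bond), and no stereocentre is created. The step needs the carbene to choose the enol ether double bond over the alkoxyarenes and benzylic positions, which the doubly oxygenated alkene and the low temperature should secure, and it needs the silyl ether to outlast KOtBu until the carbene has added, for which the bulky tert-butyldimethylsilyl group and a non-polar solvent are chosen.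

Step 13
Reactants: 25 5,7-bis(benzyloxy)-3-bromo-6,8-dimethoxy-2-(3,4,5-trimethoxyphenyl)-4H-chromen-4-one
Product: 26 5,7-dihydroxy-6,8,3',4',5'-pentamethoxyflavone
Conditions: H2 (1 atm), Pd/C (10 wt%), NaOAc, EtOAc–MeOH, rt
Reagents that add atoms: none
Why: Catalytic hydrogenolysis should cleave both aryl benzyl ethers and the vinylic C–Br bond in one operation; NaOAc takes up HBr without retarding O-debenzylation as amines can, and the C2=C3 bond of the vinylogous ester is reduced far more slowly, so the reaction is stopped once hydrogen uptake ends.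

**Compound list**

1 | syringol (2,6-dimethoxyphenol) | COc1cccc(OC)c1O | starting material
2 | benzyl bromide | BrCc1ccccc1 | starting material
3 | 2-(benzyloxy)-1,3-dimethoxybenzene | COc1cccc(OC)c1OCc1ccccc1 | intermediate
4 | 3-(benzyloxy)-1,5-dibromo-2,4-dimethoxybenzene | COc1c(Br)cc(Br)c(OC)c1OCc1ccccc1 | intermediate
5 | [3-(benzyloxy)-5-bromo-2,4-dimethoxyphenyl]lithium (not isolated) | [Li]c1cc(Br)c(OC)c(OCc2ccccc2)c1OC | intermediate
6 | dimethyl [3-(benzyloxy)-5-bromo-2,4-dimethoxyphenyl]boronate (not isolated) | COB(OC)c1cc(Br)c(OC)c(OCc2ccccc2)c1OC | intermediate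
7 | 3-(benzyloxy)-5-bromo-2,4-dimethoxyphenol | Oc1cc(Br)c(OC)c(OCc2ccccc2)c1OC | intermediate
8 | 1,3-bis(benzyloxy)-5-bromo-2,4-dimethoxybenzene | Brc1cc(OCc2ccccc2)c(OC)c(OCc2ccccc2)c1OC | intermediate
9 | [3,5-bis(benzyloxy)-2,4-dimethoxyphenyl]lithium (not isolated) | [Li]c1cc(OCc2ccccc2)c(OC)c(OCc2ccccc2)c1OC | intermediate
10 | dimethyl [3,5-bis(benzyloxy)-2,4-dimethoxyphenyl]boronate (not isolated) | COB(OC)c1cc(OCc2ccccc2)c(OC)c(OCc2ccccc2)c1OC | intermediate
11 | 3,5-bis(benzyloxy)-2,4-dimethoxyphenol | Oc1cc(OCc2ccccc2)c(OC)c(OCc2ccccc2)c1OC | intermediate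
12 | 3,4,5-trimethoxyphenylacetic acid | COc1cc(CC(=O)O)cc(OC)c1OC | starting material
13 | methyl 2-(3,4,5-trimethoxyphenyl)acetate | COC(=O)Cc1cc(OC)c(OC)c(OC)c1 | intermediate
14 | lithium enolate of 13 (not isolated; double-bond geometry not controlled) | COC(O[Li])=Cc1cc(OC)c(OC)c(OC)c1 | intermediate
15 | {[1-methoxy-2-(3,4,5-trimethoxyphenyl)ethenyl]oxy}trimethylsilane (not isolated; mixture of double-bond isomers) | COC(O[Si](C)(C)C)=Cc1cc(OC)c(OC)c(OC)c1 | intermediate
16 | methyl 2-bromo-2-(3,4,5-trimethoxyphenyl)acetate (racemic) | COC(=O)C(Br)c1cc(OC)c(OC)c(OC)c1 | intermediate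
17 | methyl 2-[3,5-bis(benzyloxy)-2,4-dimethoxyphenoxy]-2-(3,4,5-trimethoxyphenyl)acetate (racemic) | COC(=O)C(Oc1cc(OCc2ccccc2)c(OC)c(OCc2ccccc2)c1OC)c1cc(OC)c(OC)c(OC)c1 | intermediate
18 | 2-[3,5-bis(benzyloxy)-2,4-dimethoxyphenoxy]-2-(3,4,5-trimethoxyphenyl)acetic acid (racemic) | OC(=O)C(Oc1cc(OCc2ccccc2)c(OC)c(OCc2ccccc2)c1OC)c1cc(OC)c(OC)c(OC)c1 | intermediate
19 | mixed anhydride of 18 with trifluoroacetic acid (racemic, not isolated) | O=C(OC(=O)C(F)(F)F)C(Oc1cc(OCc2ccccc2)c(OC)c(OCc2ccccc2)c1OC)c1cc(OC)c(OC)c(OC)c1 | intermediate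
20 | 4,6-bis(benzyloxy)-5,7-dimethoxy-2-(3,4,5-trimethoxyphenyl)-1-benzofuran-3(2H)-one (racemic) | COc1cc(C2Oc3c(OC)c(OCc4ccccc4)c(OC)c(OCc4ccccc4)c3C2=O)cc(OC)c1OC | intermediate
21 | {[4,6-bis(benzyloxy)-5,7-dimethoxy-2-(3,4,5-trimethoxyphenyl)-1-benzofuran-3-yl]oxy}(tert-butyl)dimethylsilane | COc1cc(-c2oc3c(OC)c(OCc4ccccc4)c(OC)c(OCc4ccccc4)c3c2O[Si](C)(C)C(C)(C)C)cc(OC)c1OC | intermediate
22 | bromoform | BrC(Br)Br | starting material
23 | 4,6-bis(benzyloxy)-1,1-dibromo-6b-[(tert-butyldimethylsilyl)oxy]-3,5-dimethoxy-1a-(3,4,5-trimethoxyphenyl)-1a,6b-dihydro-1H-cyclopropa[b][1]benzofuran (racemic, ring fusion necessarily cis, not isolated) | COc1cc(C23Oc4c(OC)c(OCc5ccccc5)c(OC)c(OCc5ccccc5)c4C2(O[Si](C)(C)C(C)(C)C)C3(Br)Br)cc(OC)c1OC | intermediate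
24 | 5,7-bis(benzyloxy)-3-bromo-4-[(tert-butyldimethylsilyl)oxy]-6,8-dimethoxy-2-(3,4,5-trimethoxyphenyl)chromenylium bromide (not isolated) | COc1cc(-c2[o+]c3c(OC)c(OCc4ccccc4)c(OC)c(OCc4ccccc4)c3c(O[Si](C)(C)C(C)(C)C)c2Br)cc(OC)c1OC.[Br-] | intermediate
25 | 5,7-bis(benzyloxy)-3-bromo-6,8-dimethoxy-2-(3,4,5-trimethoxyphenyl)-4H-chromen-4-one | COc1cc(-c2oc3c(OC)c(OCc4ccccc4)c(OC)c(OCc4ccccc4)c3c(=O)c2Br)cc(OC)c1OC | intermediate
26 | 5,7-dihydroxy-6,8,3',4',5'-pentamethoxyflavone | COc1cc(-c2cc(=O)c3c(O)c(OC)c(O)c(OC)c3o2)cc(OC)c1OC | target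

**Step count**

Total steps: 13. Longest linear sequence: 11 (steps 1–5 and 8–13); steps 6–7 form the short branch to bromo ester 16.

**Steps most likely to fail**

1. Step 12. The carbene may fail to add to the crowded, tetrasubstituted C2=C3 bond before tert-butoxide strips the silyl group, or the flavylium ion may be intercepted at C2 by alkoxide and be led into ring-opened products. The fallback uses known flavone chemistry and sets out from phenol 11. C-Acetylation at its only free ring carbon (Ac2O, BF3·OEt2, 0 °C to rt) should give 1-[2,4-bis(benzyloxy)-6-hydroxy-3,5-dimethoxyphenyl]ethan-1-one F1. Claisen–Schmidt condensation with 3,4,5-trimethoxybenzaldehyde (KOH, EtOH, rt) should give (E)-1-[2,4-bis(benzyloxy)-6-hydroxy-3,5-dimethoxyphenyl]-3-(3,4,5-trimethoxyphenyl)prop-2-en-1-one F2. Oxidative cyclisation (I2 cat., DMSO, 120 °C) should give 5,7-bis(benzyloxy)-6,8-dimethoxy-2-(3,4,5-trimethoxyphenyl)-4H-chromen-4-one F3. Hydrogenolysis (H2, Pd/C, EtOAc–MeOH) then returns to the route at 26.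

2. Step 10. Trifluoroacetic acid set free during ring closure may remove the benzyl ether that ends up next to the new ketone, or the mixed anhydride may trifluoroacetylate ring A instead of closing. The fallback replaces the acylium-type electrophile by an activated amide under buffered, non-protic conditions and sets out from acid 18. Amide coupling (Me2NH·HCl, EDC·HCl, HOBt, iPr2NEt, CH2Cl2) should give 2-[3,5-bis(benzyloxy)-2,4-dimethoxyphenoxy]-N,N-dimethyl-2-(3,4,5-trimethoxyphenyl)acetamide F4. Activation with (CF3SO2)2O and 2-fluoropyridine (CH2Cl2, −78 °C to 0 °C) should cyclise it onto the free ring-A carbon to give 4,6-bis(benzyloxy)-5,7-dimethoxy-N,N-dimethyl-2-(3,4,5-trimethoxyphenyl)-1-benzofuran-3-amine F5. Hydrolysis of this enamine with dilute aqueous HCl in THF returns to the route at 20.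

3. Step 13. Over-reduction of the C2=C3 bond to the flavanone, or stalling after only partial debenzylation or debromination, may spoil the one-pot global hydrogenolysis. The fallback separates the two events and avoids hydrogen gas, setting out from 25. Lewis-acid debenzylation (BCl3, pentamethylbenzene, CH2Cl2, −78 °C) should give 3-bromo-5,7-dihydroxy-6,8-dimethoxy-2-(3,4,5-trimethoxyphenyl)-4H-chromen-4-one F6. Formate-driven hydrodebromination (Pd(OAc)2, PPh3, HCO2H, Et3N, DMF, 60 °C) then returns to the route at 26.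

**Further compounds**

F1 | step 12 | 1-[2,4-bis(benzyloxy)-6-hydroxy-3,5-dimethoxyphenyl]ethan-1-one | CC(=O)c1c(O)c(OC)c(OCc2ccccc2)c(OC)c1OCc1ccccc1
F2 | step 12 | (E)-1-[2,4-bis(benzyloxy)-6-hydroxy-3,5-dimethoxyphenyl]-3-(3,4,5-trimethoxyphenyl)prop-2-en-1-one | COc1cc(/C=C/C(=O)c2c(O)c(OC)c(OCc3ccccc3)c(OC)c2OCc2ccccc2)cc(OC)c1OC
F3 | step 12 | 5,7-bis(benzyloxy)-6,8-dimethoxy-2-(3,4,5-trimethoxyphenyl)-4H-chromen-4-one | COc1cc(-c2cc(=O)c3c(OCc4ccccc4)c(OC)c(OCc4ccccc4)c(OC)c3o2)cc(OC)c1OC
F4 | step 10 | 2-[3,5-bis(benzyloxy)-2,4-dimethoxyphenoxy]-N,N-dimethyl-2-(3,4,5-trimethoxyphenyl)acetamide (racemic) | CN(C)C(=O)C(Oc1cc(OCc2ccccc2)c(OC)c(OCc2ccccc2)c1OC)c1cc(OC)c(OC)c(OC)c1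
F5 | step 10 | 4,6-bis(benzyloxy)-5,7-dimethoxy-N,N-dimethyl-2-(3,4,5-trimethoxyphenyl)-1-benzofuran-3-amine | COc1cc(-c2oc3c(OC)c(OCc4ccccc4)c(OC)c(OCc4ccccc4)c3c2N(C)C)cc(OC)c1OC
F6 | step 13 | 3-bromo-5,7-dihydroxy-6,8-dimethoxy-2-(3,4,5-trimethoxyphenyl)-4H-chromen-4-one | COc1cc(-c2oc3c(OC)c(O)c(OC)c(O)c3c(=O)c2Br)cc(OC)c1OC
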